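**Retrosynthetic overview** (carotenoid numbering)
1. C11=C12 is cut by a Wittig disconnection into the C15 phosphonium salt 17 and the C15 aldehyde ester 21; 21 comes from the C10 dialdehyde 18 and the C5 phosphonate 19, and the C8′ ester is reduced last.
2. Salt 17 comes from dienyl carbinol 15 through its pentadienyl cation (PPh3·HBr).
3. The key C6–C7 bond is made by a [2,3]-Wittig rearrangement of ring allyl pentadienyl ether 13, which transfers the ring C–O chirality to C-6, cis to the C-3 oxygen.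
4. The only ring is closed before that, by ring-closing metathesis of dienol 8; its sacrificial carbinol is set by Felkin–Anh addition to α-silyloxy aldehyde 6.
5. C-3 is bought in (R)-glycidol, which prenyl Grignard opens through its tertiary terminus to build the gem-dimethyl carbon.

Assumption: the target is read as all-E (3S,6R)-3-hydroxy-8′-apo-ε-caroten-8′-ol (ring OH cis to the polyene); 1, 2, 7, 10, 18 and 19 are taken as catalogue compounds.

**Route**

Step 1
Reactants: 1 (R)-glycidol; 2 prenylmagnesium chloride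
Product: 3 (S)-4,4-dimethylhex-5-ene-1,2-diol
Conditions: 2 (2.5 equiv), THF, −20 → 0 °C; H2O work-up
Reagents that add atoms: none
Why: After the first equivalent has deprotonated the hydroxyl, the allylic Grignard opens the epoxide CH2 through its γ-carbon (SE2′ epoxide opening, the usual course for prenyl Grignard without copper), which builds the quaternary carbon with a vinyl handle and leaves the bought stereocentre (the future C-3) untouched.

Step 2
Reactants: 3 (S)-4,4-dimethylhex-5-ene-1,2-diol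
Product: 4 (S)-4,4-dimethyl-1,2-bis(triethylsilyloxy)hex-5-ene
Conditions: Et3SiCl (2.4 equiv), imidazole, CH2Cl2, 0 °C → rt
Reagents that add atoms: chlorotriethylsilane, CC[Si](CC)(CC)Cl
Why: Routine silyl ether formation gives a non-chelating α-silyloxy group for step 4 and a primary silyl ether that can be oxidised selectively in step 3.

Step 3
Reactants: 4 (S)-4,4-dimethyl-1,2-bis(triethylsilyloxy)hex-5-ene
Product: 6 (S)-4,4-dimethyl-2-(triethylsilyloxy)hex-5-enal, via alkoxysulfonium chloride 5 (not isolated)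
Conditions: (COCl)2, DMSO, CH2Cl2, −78 → −30 °C; then Et3N, → 0 °C; used crude
Reagents that add atoms: none
Why: Under Swern conditions the chlorosulfonium reagent cleaves only the unhindered primary triethylsilyl ether and oxidises it in place (selective Swern oxidation of a primary silyl ether), so the secondary silyl ether and the α-stereocentre survive.

Step 4
Reactants: 6 (S)-4,4-dimethyl-2-(triethylsilyloxy)hex-5-enal; 7 isopropenylmagnesium bromide
Product: 8 (3R,4S)-2,6,6-trimethyl-4-(triethylsilyloxy)octa-1,7-dien-3-ol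
Conditions: THF, −78 °C; H2O work-up
Reagents that add atoms: none
Why: Grignard 1,2-addition under non-chelating conditions follows the polar Felkin–Anh model, so the nucleophile enters anti to the α-silyloxy group and sets the new carbinol 3,4-anti (expected about 4–5:1; the minor syn isomer is removed by chromatography after step 5).

Step 5
Reactants: 8 (3R,4S)-2,6,6-trimethyl-4-(triethylsilyloxy)octa-1,7-dien-3-ol
Product: 9 (1R,6S)-2,4,4-trimethyl-6-(triethylsilyloxy)cyclohex-2-en-1-ol
Conditions: second-generation Grubbs catalyst RuCl2(=CHPh)(H2IMes)(PCy3) (5 mol %), CH2Cl2, 40 °C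
Reagents that add atoms: none
Why: Ring-closing metathesis of the 1,1-disubstituted and the monosubstituted alkene, helped by the gem-dimethyl group and the allylic hydroxyl, gives the trisubstituted cyclohexene with loss of ethene; both stereocentres are untouched and now sit cis on the ring.

Step 6
Reactants: 10 3-methylpenta-1,4-dien-3-ol
Product: 11 (E)-5-bromo-3-methylpenta-1,3-diene
Conditions: PBr3 (0.4 equiv), Et2O, −20 → 0 °C; used crude
Reagents that add atoms: phosphorus tribromide, BrP(Br)Br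
Why: PBr3 turns the tertiary bis-allylic alcohol into the conjugated primary bromide with allylic transposition (SN2′-type bromination); any Z isomer is harmless because this double bond becomes a single bond in step 9.

Step 7
Reactants: 9 (1R,6S)-2,4,4-trimethyl-6-(triethylsilyloxy)cyclohex-2-en-1-ol; 11 (E)-5-bromo-3-methylpenta-1,3-diene
Product: 13 (1R,6S)-1-[(2E)-3-methylpenta-2,4-dienyloxy]-2,4,4-trimethyl-6-(triethylsilyloxy)cyclohex-2-ene, via potassium alkoxide 12 (not isolated)
Conditions: KN(SiMe3)2, THF, −78 °C; then 11 (1.5 equiv), Bu4NI (cat.), −78 → −20 °C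
Reagents that add atoms: none
Why: Williamson ether synthesis with the very reactive pentadienylic bromide runs below −20 °C, where 1,2-silyl migration to the neighbouring oxygen is slow, and no stereocentre is affected.

Step 8
Reactants: 13 (1R,6S)-1-[(2E)-3-methylpenta-2,4-dienyloxy]-2,4,4-trimethyl-6-(triethylsilyloxy)cyclohex-2-ene
Product: 15 (2E)-3-methyl-1-[(1R,4S)-2,6,6-trimethyl-4-(triethylsilyloxy)cyclohex-2-en-1-yl]penta-2,4-dien-1-ol, via lithiated ether 14 (not isolated)
Conditions: n-BuLi (1.3 equiv), THF, −78 → −40 °C; then H2O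
Reagents that add atoms: none
Why: Deprotonation at the doubly allylic O–CH2 triggers a [2,3]-Wittig rearrangement through a five-membered envelope transition state in which the carbanion is delivered suprafacially to the ring alkene carbon on the face of the breaking C–O bond, so the new C–C bond and its stereocentre (C-6) are set cis to the silyloxy group by 1,3-chirality transfer while the sacrificial carbinol carbon becomes the ring alkene (the new exocyclic carbinol forms as a mixture and is destroyed in step 9).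

Step 9
Reactants: 15 (2E)-3-methyl-1-[(1R,4S)-2,6,6-trimethyl-4-(triethylsilyloxy)cyclohex-2-en-1-yl]penta-2,4-dien-1-ol
Product: 17 [(2E,4E)-5-[(1R,4S)-4-hydroxy-2,6,6-trimethylcyclohex-2-en-1-yl]-3-methylpenta-2,4-dienyl]triphenylphosphonium bromide, via silylated phosphonium bromide 16 (not isolated)
Conditions: PPh3·HBr (1.2 equiv), MeOH, 0 °C → rt, 16 h
Reagents that add atoms: triphenylphosphine hydrobromide, [PH+](c1ccccc1)(c1ccccc1)c1ccccc1.[Br-]
Why: Acid ionises the dienyl carbinol to the same pentadienyl cation that vinyl-ionols give in the classical C15 Wittig-salt preparation, PPh3 captures it at the unhindered terminus (SN1-type allylic substitution) to give the conjugated E,E-dienyl salt, and the methanolic acid removes the triethylsilyl group without involving the ring stereocentres.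

Step 10
Reactants: 18 (2E,4E,6E)-2,7-dimethylocta-2,4,6-trienedial; 19 ethyl (E)-4-(diethoxyphosphoryl)-2-methylbut-2-enoate
Product: 21 ethyl (2E,4E,6E,8E,10E)-2,6,11-trimethyl-12-oxododeca-2,4,6,8,10-pentaenoate, via phosphonate carbanion 20 (not isolated)
Conditions: 19, NaH, THF, 0 °C; then added to 18 (2.5 equiv), −20 °C → rt
Reagents that add atoms: none
Why: Horner–Wadsworth–Emmons olefination of the dialdehyde used in excess gives the mono-adduct with a new E double bond and keeps the second aldehyde for step 11.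

Step 11
Reactants: 17 [(2E,4E)-5-[(1R,4S)-4-hydroxy-2,6,6-trimethylcyclohex-2-en-1-yl]-3-methylpenta-2,4-dienyl]triphenylphosphonium bromide; 21 ethyl (2E,4E,6E,8E,10E)-2,6,11-trimethyl-12-oxododeca-2,4,6,8,10-pentaenoate
Product: 23 ethyl (all-E)-(3S,6R)-3-hydroxy-8′-apo-ε-caroten-8′-oate, via phosphorus ylide 22 (not isolated)
Conditions: NaOEt, EtOH/CH2Cl2, 0 °C → rt; then EtOH, reflux (11Z → 11E)
Reagents that add atoms: none
Why: Wittig olefination of the allylic ylide with the polyenal forms C11=C12, and the 11Z isomer that also forms is equilibrated thermally to the all-E polyene as is standard for carotenoids, with the stereocentres unaffected.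

Step 12
Reactants: 23 ethyl (all-E)-(3S,6R)-3-hydroxy-8′-apo-ε-caroten-8′-oate
Product: 24 (all-E)-(3S,6R)-3-hydroxy-8′-apo-ε-caroten-8′-ol
Conditions: i-Bu2AlH (3.5 equiv), CH2Cl2, −78 → −40 °C; H2O work-up
Reagents that add atoms: none
Why: DIBAL-H 1,2-reduction of the conjugated ester gives the primary allylic alcohol without touching the polyene or the stereocentres.

**Compound list**
1 | (R)-glycidol | OC[C@@H]1CO1 | starting material
2 | prenylmagnesium chloride (3-methylbut-2-enylmagnesium chloride) | CC(C)=CC[Mg]Cl | starting material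
3 | (S)-4,4-dimethylhex-5-ene-1,2-diol | C=CC(C)(C)C[C@H](O)CO | intermediate
4 | (S)-4,4-dimethyl-1,2-bis(triethylsilyloxy)hex-5-ene | C=CC(C)(C)C[C@H](O[Si](CC)(CC)CC)CO[Si](CC)(CC)CC | intermediate
5 | {[(2S)-4,4-dimethyl-2-(triethylsilyloxy)hex-5-enyl]oxy}dimethylsulfonium chloride | C=CC(C)(C)C[C@H](O[Si](CC)(CC)CC)CO[S+](C)C.[Cl-] | intermediate
6 | (S)-4,4-dimethyl-2-(triethylsilyloxy)hex-5-enal | C=CC(C)(C)C[C@H](O[Si](CC)(CC)CC)C=O | intermediate
7 | isopropenylmagnesium bromide | CC(=C)[Mg]Br | starting material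
8 | (3R,4S)-2,6,6-trimethyl-4-(triethylsilyloxy)octa-1,7-dien-3-ol | C=C(C)[C@@H](O)[C@@H](O[Si](CC)(CC)CC)CC(C)(C)C=C | intermediate
9 | (1R,6S)-2,4,4-trimethyl-6-(triethylsilyloxy)cyclohex-2-en-1-ol (OH and OSiEt3 cis) | CC1=CC(C)(C)C[C@H](O[Si](CC)(CC)CC)[C@@H]1O | intermediate
10 | 3-methylpenta-1,4-dien-3-ol | C=CC(C)(O)C=C | starting material
11 | (E)-5-bromo-3-methylpenta-1,3-diene | C=C/C(C)=C/CBr | intermediate
12 | potassium (1R,6S)-2,4,4-trimethyl-6-(triethylsilyloxy)cyclohex-2-en-1-olate | CC1=CC(C)(C)C[C@H](O[Si](CC)(CC)CC)[C@@H]1[O-].[K+] | intermediate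
13 | (1R,6S)-1-[(2E)-3-methylpenta-2,4-dienyloxy]-2,4,4-trimethyl-6-(triethylsilyloxy)cyclohex-2-ene | CC1=CC(C)(C)C[C@H](O[Si](CC)(CC)CC)[C@@H]1OC/C=C(C)/C=C | intermediate
14 | (1R,6S)-1-[(2E)-1-lithio-3-methylpenta-2,4-dienyloxy]-2,4,4-trimethyl-6-(triethylsilyloxy)cyclohex-2-ene | CC1=CC(C)(C)C[C@H](O[Si](CC)(CC)CC)[C@@H]1OC([Li])/C=C(C)/C=C | intermediate
15 | (2E)-3-methyl-1-[(1R,4S)-2,6,6-trimethyl-4-(triethylsilyloxy)cyclohex-2-en-1-yl]penta-2,4-dien-1-ol (mixture at the carbinol carbon; side chain cis to OSiEt3) | CC1=C[C@@H](O[Si](CC)(CC)CC)CC(C)(C)[C@H]1C(O)/C=C(C)/C=C | intermediate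
16 | [(2E,4E)-3-methyl-5-[(1R,4S)-2,6,6-trimethyl-4-(triethylsilyloxy)cyclohex-2-en-1-yl]penta-2,4-dienyl]triphenylphosphonium bromide | CC1=C[C@@H](O[Si](CC)(CC)CC)CC(C)(C)[C@H]1/C=C/C(C)=C/C[P+](c2ccccc2)(c2ccccc2)c2ccccc2.[Br-] | intermediate
17 | [(2E,4E)-5-[(1R,4S)-4-hydroxy-2,6,6-trimethylcyclohex-2-en-1-yl]-3-methylpenta-2,4-dienyl]triphenylphosphonium bromide | CC1=C[C@@H](O)CC(C)(C)[C@H]1/C=C/C(C)=C/C[P+](c2ccccc2)(c2ccccc2)c2ccccc2.[Br-] | intermediate
18 | (2E,4E,6E)-2,7-dimethylocta-2,4,6-trienedial | O=C/C(C)=C/C=C/C=C(C)/C=O | starting material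
19 | ethyl (E)-4-(diethoxyphosphoryl)-2-methylbut-2-enoate | CCOC(=O)/C(C)=C/CP(=O)(OCC)OCC | starting material
20 | sodium salt of the C-4 carbanion of 19 | CCOC(=O)/C(C)=C/[CH-]P(=O)(OCC)OCC.[Na+] | intermediate
21 | ethyl (2E,4E,6E,8E,10E)-2,6,11-trimethyl-12-oxododeca-2,4,6,8,10-pentaenoate | CCOC(=O)/C(C)=C/C=C/C(C)=C/C=C/C=C(C)/C=O | intermediate
22 | [(2E,4E)-5-[(1R,4S)-4-hydroxy-2,6,6-trimethylcyclohex-2-en-1-yl]-3-methylpenta-2,4-dienylidene]triphenylphosphorane | CC1=C[C@@H](O)CC(C)(C)[C@H]1/C=C/C(C)=C/C=P(c2ccccc2)(c2ccccc2)c2ccccc2 | intermediate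
23 | ethyl (all-E)-(3S,6R)-3-hydroxy-8′-apo-ε-caroten-8′-oate | CC1=C[C@@H](O)CC(C)(C)[C@H]1/C=C/C(C)=C/C=C/C(C)=C/C=C/C=C(C)/C=C/C=C(\C)C(=O)OCC | intermediate
24 | (all-E)-(3S,6R)-3-hydroxy-8′-apo-ε-caroten-8′-ol, i.e. (2E,4E,6E,8E,10E,12E,14E,16E)-17-[(1R,4S)-4-hydroxy-2,6,6-trimethylcyclohex-2-en-1-yl]-2,6,11,15-tetramethylheptadeca-2,4,6,8,10,12,14,16-octaen-1-ol | CC1=C[C@@H](O)CC(C)(C)[C@H]1/C=C/C(C)=C/C=C/C(C)=C/C=C/C=C(C)/C=C/C=C(\C)CO | target

**Step count**
Total: 12 steps. Longest linear sequence: 10 steps (1–5, 7, 8, 9, 11, 12).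

**Steps most likely to fail**

Step 4 (Felkin–Anh selectivity of an α-triethylsilyloxy aldehyde may be low). Fallback: set out from 8 taken on unseparated from its C-3 epimer (3S,4S)-2,6,6-trimethyl-4-(triethylsilyloxy)octa-1,7-dien-3-ol F1. Ring closure as in step 5 then gives 9 mixed with (1S,6S)-2,4,4-trimethyl-6-(triethylsilyloxy)cyclohex-2-en-1-ol F2. Dess–Martin oxidation converges both on (S)-2,4,4-trimethyl-6-(triethylsilyloxy)cyclohex-2-en-1-one F3. LiBH(s-Bu)3 (THF, −78 °C) then adds hydride 1,2 from the face away from the silyloxy group, so the route is rejoined at 9 with the carbinol set by cyclic instead of acyclic stereocontrol.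

Step 7 (the alkoxide may shift the neighbouring silyl group, and bromide 11 is labile). Fallback: set out from 9 and 10 and avoid any alkoxide. Alcohol 10 is transposed with catalytic Ph3SiOReO3 (Et2O, −50 °C) to (2E)-3-methylpenta-2,4-dien-1-ol F4. Cl3CCN with catalytic DBU converts this into (2E)-3-methylpenta-2,4-dienyl 2,2,2-trichloroacetimidate F5. Alcohol 9 is then alkylated with F5 under catalytic TfOH (CH2Cl2/cyclohexane, −40 °C), which returns to the route at 13.

Step 8 (the delocalised pentadienyl anion may be too unreactive towards the hindered ring alkene, or may react by [1,2] or [1,4] shifts). Fallback: set out from 9 and deliver a one-carbon unit with a non-stabilised carbanion (the Still variant of the Wittig rearrangement), then build the chain by proven ionone chemistry.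
- Alkoxide 12 (from KH) is alkylated with Bu3SnCH2I to tributyl({[(1R,6S)-2,4,4-trimethyl-6-(triethylsilyloxy)cyclohex-2-en-1-yl]oxy}methyl)stannane F6.
- n-BuLi (THF, −78 °C) gives by tin–lithium exchange (1R,6S)-1-(lithiomethoxy)-2,4,4-trimethyl-6-(triethylsilyloxy)cyclohex-2-ene F7, which rearranges [2,3] to [(1R,4S)-2,6,6-trimethyl-4-(triethylsilyloxy)cyclohex-2-en-1-yl]methanol F8.
- Dess–Martin oxidation gives (1R,4S)-2,6,6-trimethyl-4-(triethylsilyloxy)cyclohex-2-ene-1-carbaldehyde F9.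
- The neutral stabilised ylide Ph3P=CHC(O)CH3 (toluene, 90 °C) gives (E)-4-[(1R,4S)-2,6,6-trimethyl-4-(triethylsilyloxy)cyclohex-2-en-1-yl]but-3-en-2-one F10.
- CH2=CHMgBr gives (1E)-3-methyl-1-[(1R,4S)-2,6,6-trimethyl-4-(triethylsilyloxy)cyclohex-2-en-1-yl]penta-1,4-dien-3-ol F11.
- PPh3·HBr in MeOH converts F11 (through 16) into 17, where the route is rejoined.

**Further compounds**
F1 | step 4 | (3S,4S)-2,6,6-trimethyl-4-(triethylsilyloxy)octa-1,7-dien-3-ol | C=C(C)[C@H](O)[C@@H](O[Si](CC)(CC)CC)CC(C)(C)C=C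
F2 | step 4 | (1S,6S)-2,4,4-trimethyl-6-(triethylsilyloxy)cyclohex-2-en-1-ol | CC1=CC(C)(C)C[C@H](O[Si](CC)(CC)CC)[C@H]1O
F3 | step 4 | (S)-2,4,4-trimethyl-6-(triethylsilyloxy)cyclohex-2-en-1-one | CC1=CC(C)(C)C[C@H](O[Si](CC)(CC)CC)C1=O
F4 | step 7 | (2E)-3-methylpenta-2,4-dien-1-ol | OC/C=C(C)/C=C
F5 | step 7 | (2E)-3-methylpenta-2,4-dienyl 2,2,2-trichloroacetimidate | N=C(OC/C=C(C)/C=C)C(Cl)(Cl)Cl
F6 | step 8 | tributyl({[(1R,6S)-2,4,4-trimethyl-6-(triethylsilyloxy)cyclohex-2-en-1-yl]oxy}methyl)stannane | CC1=CC(C)(C)C[C@H](O[Si](CC)(CC)CC)[C@@H]1OC[Sn](CCCC)(CCCC)CCCC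
F7 | step 8 | (1R,6S)-1-(lithiomethoxy)-2,4,4-trimethyl-6-(triethylsilyloxy)cyclohex-2-ene | CC1=CC(C)(C)C[C@H](O[Si](CC)(CC)CC)[C@@H]1OC[Li]
F8 | step 8 | [(1R,4S)-2,6,6-trimethyl-4-(triethylsilyloxy)cyclohex-2-en-1-yl]methanol | CC1=C[C@@H](O[Si](CC)(CC)CC)CC(C)(C)[C@H]1CO
F9 | step 8 | (1R,4S)-2,6,6-trimethyl-4-(triethylsilyloxy)cyclohex-2-ene-1-carbaldehyde | CC1=C[C@@H](O[Si](CC)(CC)CC)CC(C)(C)[C@H]1C=O
F10 | step 8 | (E)-4-[(1R,4S)-2,6,6-trimethyl-4-(triethylsilyloxy)cyclohex-2-en-1-yl]but-3-en-2-one | CC1=C[C@@H](O[Si](CC)(CC)CC)CC(C)(C)[C@H]1/C=C/C(C)=O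
F11 | step 8 | (1E)-3-methyl-1-[(1R,4S)-2,6,6-trimethyl-4-(triethylsilyloxy)cyclohex-2-en-1-yl]penta-1,4-dien-3-ol | CC1=C[C@@H](O[Si](CC)(CC)CC)CC(C)(C)[C@H]1/C=C/C(C)(O)C=C
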